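**Retrosynthetic overview**

1. Numbering used: C1 = methyl-bearing quaternary fusion carbon (CH3 = C15); C2 = its CH–OAc neighbour; C3, C4 = CH2; C5=C6 = the Z-alkene (CH3 = C16); C7 = lactone O–CH; C8 = C–OH; C9 = CH–OAc; C10 = fusion CH; C11 = CH–CH3 (C20); C12 = CH–O2CPr; C13=C14 = ring alkene; C17/C18/C19 = lactone CH, its CH3, C=O.
2. Last ring: the ten-membered ring, closed at C5=C6 by ring-closing metathesis of a 5,6-seco diene; before that, C12 is set by Luche reduction and Mitsunobu butanoylation, and C2 by CBS reduction.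
3. Key disconnection: C14–C1 and C11–C10 by a silicon-tethered type 2 intramolecular Diels–Alder reaction of a (Z)-2-silyloxy-1,3-pentadiene (C11–C14, from ethyl vinyl ketone) onto the (E)-C10=C1 enone (C2 ketone); Saegusa oxidation of the bridgehead silyl enol ether then gives the C12 ketone with the C13=C14 alkene.
4. Enabling feature: the oxygens on C9 and C12 are 1,4-related across the new C10–C11 bond of the cyclohexene ring (O–C9–C10–C11–C12–O), so one silicon atom can bridge them as a temporary seven-membered 1,3-dioxa-2-silepane; the C2 oxygen next to C1 supplies the activating ketone, and the C12–O/C13=C14 allylic ester is a masked enone, hence a 2-silyloxy diene.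
5. Dienophile: Wittig olefination at C10 of a γ-lactone aldehyde whose C7, C8, C9 are C2, C3, C4 of diacetone-D-glucose (C8 and C17 by amide-enolate addition to the 3-ulose); ring order: γ-lactone, then cyclohexene (with the temporary silacycle), then ten-membered ring.

Key step: step 12

Remark: the target is read from its SMILES as the (1S,2R,5Z,7S,8S,9R,10S,11R,12R,17R) isomer in the numbering of line 1; "as in 28" below means the same spatial arrangement, whatever the CIP letter; compounds 1, 3, 11, 12, 18 and all reagents are assumed to be purchased.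

Step 1
Reactants: 1 1,2:5,6-di-O-isopropylidene-α-D-glucofuranose (diacetone-D-glucose)
Product: 2 1,2:5,6-di-O-isopropylidene-α-D-ribo-hexofuranos-3-ulose
Conditions: TEMPO (cat.), KBr (cat.), NaOCl, NaHCO3, CH2Cl2/H2O, 0 °C; PhMe azeotrope
Reagents that add atoms: none
Why: TEMPO/NaOCl (oxoammonium) oxidation converts the only free hydroxyl, the secondary 3-OH, into the ketone without touching the two acetonides, and no stereocentre is formed.

Step 2
Reactants: 2 1,2:5,6-di-O-isopropylidene-α-D-ribo-hexofuranos-3-ulose; 3 N,N-dimethylpropanamide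
Product: 4 3-C-[(2R)-1-(dimethylamino)-1-oxopropan-2-yl]-1,2:5,6-di-O-isopropylidene-α-D-allofuranose
Conditions: LiN(iPr)2, 3, THF, −78 °C; then 2, −78 °C; AcOH quench at −78 °C
Reagents that add atoms: none
Why: Aldol-type 1,2-addition of the Z(O)-lithium amide enolate should occur on the exo face of the cis-fused bicyclic ulose, anti to the 1,2-acetonide (the usual course for nucleophiles with this ketone), which sets C8, while a chair Zimmerman–Traxler transition state that leans away from the side chain on sugar C4 places the enolate methyl anti to sugar C2 and so sets C17 as R.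

Step 3
Reactants: 4 3-C-[(2R)-1-(dimethylamino)-1-oxopropan-2-yl]-1,2:5,6-di-O-isopropylidene-α-D-allofuranose
Product: 5 3-C-[(2R)-1-(dimethylamino)-1-oxopropan-2-yl]-2,3:5,6-di-O-isopropylidene-D-allofuranose (free lactol, anomers)
Conditions: acetone, H2SO4 (cat.), rt
Reagents that add atoms: none
Why: Acid-catalysed acetal migration, in which the anomeric C–O bond of the 1,2-acetonide ionises and the cis tertiary 3-OH captures the isopropylidene oxocarbenium ion, should give the thermodynamically preferred cis-fused 2,3-acetonide with a free lactol (the pattern shown by ribose, allose and mannose acetonides) without changing any chain stereocentre.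

Step 4
Reactants: 5 3-C-[(2R)-1-(dimethylamino)-1-oxopropan-2-yl]-2,3:5,6-di-O-isopropylidene-D-allofuranose
Product: 6 1,2-dideoxy-4-C-[(2R)-1-(dimethylamino)-1-oxopropan-2-yl]-3,4:6,7-di-O-isopropylidene-D-allo-hept-1-enitol (free 5-OH)
Conditions: Ph3PCH3Br, KOtBu, THF, 0 °C → reflux
Reagents that add atoms: methyltriphenylphosphonium bromide (gives Ph3P=CH2 in the flask), C[P+](c1ccccc1)(c1ccccc1)c1ccccc1.[Br-]
Why: Wittig methylenation of the ring-opened hydroxy-aldehyde form of the lactol (standard for 2,3-O-isopropylidene furanoses) installs the vinyl group (C6) and frees only the former ring oxygen as the C9 hydroxyl, the tertiary amide being inert to the alkoxide.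

Step 5
Reactants: 6 1,2-dideoxy-4-C-[(2R)-1-(dimethylamino)-1-oxopropan-2-yl]-3,4:6,7-di-O-isopropylidene-D-allo-hept-1-enitol
Product: 7 5-O-(4-methoxybenzyl) ether of 6
Conditions: NaH, 4-methoxybenzyl chloride, Bu4NI (cat.), DMF, 0 °C → rt
Reagents that add atoms: 4-methoxybenzyl chloride, COc1ccc(CCl)cc1
Why: Williamson etherification masks the single free hydroxyl (O9) as a PMB ether that survives the acid of step 6, blocks O9 from lactonisation and from glycol cleavage, and is removable oxidatively.

Step 6
Reactants: 7 5-O-(4-methoxybenzyl) ether of 6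
Product: 9 (3R,4S,5S)-4-[(1R,2R)-2,3-dihydroxy-1-(4-methoxybenzyloxy)propyl]-5-ethenyl-4-hydroxy-3-methyloxolan-2-one, via tetraol amide 8 (not isolated)
Conditions: AcOH/H2O 4:1, 70 °C; then CSA (cat.), PhMe, 60 °C
Reagents that add atoms: none
Why: Acidic hydrolysis removes both isopropylidene acetals and the freed C7 hydroxyl, the only free γ-hydroxyl because O9 is blocked, attacks the protonated amide (N→O acyl transfer, 5-exo-trig, favoured over the δ-closure onto the side-chain diol) to close the γ-lactone with loss of dimethylamine and without touching a stereocentre.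

Step 7
Reactants: 9 (3R,4S,5S)-4-[(1R,2R)-2,3-dihydroxy-1-(4-methoxybenzyloxy)propyl]-5-ethenyl-4-hydroxy-3-methyloxolan-2-one
Product: 10 (2S)-2-[(2S,3S,4R)-2-ethenyl-3-hydroxy-4-methyl-5-oxooxolan-3-yl]-2-(4-methoxybenzyloxy)acetaldehyde
Conditions: NaIO4, THF/H2O, 0 °C
Reagents that add atoms: none
Why: Periodate glycol cleavage (Malaprade reaction) of the terminal 1,2-diol removes the extra sugar carbon and reveals the C10 aldehyde, the tertiary 8-OH and the PMB-protected O9 offering no second vicinal diol.

Step 8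
Reactants: 11 4-methylpent-4-enoic acid; 12 ethyltriphenylphosphonium bromide (2 equiv)
Product: 15 6-methyl-2-(triphenyl-λ5-phosphanylidene)hept-6-en-3-one, via 4-methylpent-4-enoyl chloride 13 (not isolated), via ethylidene(triphenyl)phosphorane 14 (not isolated)
Conditions: 11, (COCl)2, DMF (cat.), CH2Cl2, rt, evaporate; 12, n-BuLi, THF, 0 °C; add 13 at −78 °C → rt
Reagents that add atoms: none
Why: C-acylation of a non-stabilised ylide by an acid chloride, the second equivalent of ylide deprotonating the acylphosphonium salt (transylidation), gives the stabilised α-methyl acyl ylide.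

Step 9
Reactants: 10 (2S)-2-[(2S,3S,4R)-2-ethenyl-3-hydroxy-4-methyl-5-oxooxolan-3-yl]-2-(4-methoxybenzyloxy)acetaldehyde; 15 6-methyl-2-(triphenyl-λ5-phosphanylidene)hept-6-en-3-one
Product: 16 lactone of 9 carrying at its C4 a (1R,2E)-1-(4-methoxybenzyloxy)-3,7-dimethyl-4-oxoocta-2,7-dien-1-yl chain (C9–C10=C1(CH3)–C2(=O)–C3–C4–C5(CH3)=CH2)
Conditions: PhMe, 90 °C
Reagents that add atoms: none
Why: Wittig olefination with the stabilised α-methyl keto ylide under neutral conditions should give the (E)-trisubstituted enone (C9 cis to the C1 methyl, C9 trans to C2) without epimerising the α-alkoxy aldehyde.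

Step 10
Reactants: 16 PMB-protected lactone enone
Product: 17 lactone of 9 carrying at its C4 a (1R,2E)-1-hydroxy-3,7-dimethyl-4-oxoocta-2,7-dien-1-yl chain
Conditions: DDQ, CH2Cl2/pH 7 buffer, 0 °C
Reagents that add atoms: none
Why: DDQ oxidises the electron-rich PMB ether to its oxocarbenium ion, which water hydrolyses, so the C9 hydroxyl is freed under neutral conditions that spare the enone, the lactone and the alkenes.

Step 11
Reactants: 17 lactone γ-hydroxy enone; 18 pent-1-en-3-one (ethyl vinyl ketone)
Product: 20 C9-O-{[(3Z)-penta-1,3-dien-3-yloxy]di(propan-2-yl)silyl} ether of 17, via dienyloxysilyl triflate 19 (not isolated)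
Conditions: iPr2Si(OTf)2, Et3N, 18, CH2Cl2, −78 °C; then 17, −78 → −20 °C
Reagents that add atoms: diisopropylsilyl bis(trifluoromethanesulfonate), CC(C)[Si](OS(=O)(=O)C(F)(F)F)(OS(=O)(=O)C(F)(F)F)C(C)C
Why: Soft enolisation of ethyl vinyl ketone by the silyl triflate and Et3N should give the thermodynamically favoured (Z)-2-silyloxy diene (methyl cis to oxygen), and the remaining hindered Si–OTf then silylates the secondary C9 hydroxyl in preference to the tertiary 8-OH, giving the mixed silyl ketal (temporary silicon connection).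

Step 12
Reactants: 20 silyl-ketal-tethered triene
Product: 21 3,3-di(propan-2-yl)-2,4-dioxa-3-silabicyclo[4.3.1]dec-1(9)-ene cycloadduct (ring atoms 1 = C12, 5 = C9, 6 = C10, 7 = C1, 8 = C14, 9 = C13, 10 = C11) bearing the lactone on C9, CH3 and 4-methylpent-4-enoyl on C1, CH3 on C11; stereocentres as in 28
Conditions: PhMe (0.01 M), BHT, 150 °C, sealed tube
Reagents that add atoms: none
Why: Thermal concerted [4πs+2πs] cycloaddition in the type 2 intramolecular mode (tether on C2 of the diene, here through the enol oxygen), HOMO of the (Z)-2-silyloxy diene against LUMO of the enone, the closest known reaction type being the silyl-ketal-tethered type 2 intramolecular Diels–Alder reaction that gives bridgehead alkenes. The cyclohexene ring (C1, C10, C11, C12, C13, C14) closes by the cycloaddition itself through the new C11–C10 and C14–C1 bonds, and the seven-membered 1,3-dioxa-2-silepane (C9, C10, C11, C12, O, Si, O) closes with it as the bridging ring, its bridgehead C12=C13 bond being the regiodefined silyl enol ether. Regiochemistry is secured twice, because the tether can only bring C10 to C11 and because the nucleophilic enol-ether terminus C11 matches the enone β-carbon C10 (C14 to the α-carbon C1). C1 and C10 follow from suprafacial addition to the (E)-alkene, which keeps C2 anti to C9 and the C1 methyl syn to C9 (trans ring fusion). C11 follows from the short tether, which forces C9 endo, and from the (Z)-enol ether, which keeps its methyl outside, so the C11 methyl ends cis to C9 and to the C1 methyl. The step needs facial selectivity, which the C9 stereocentre provides through A(1,3) strain with the C1 methyl (C9–H lies in the alkene plane, so the silicon-bearing oxygen and with it the diene sit on one face and the quaternary lactone carbon C8 on the other), and it needs cycloaddition to outrun loss of the dienol ether, which intramolecularity and matched electron demand should provide.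

Step 13
Reactants: 21 bridged cycloadduct (C2 ketone)
Product: 22 (2R)-alcohol of 21
Conditions: (S)-2-methyl-CBS-oxazaborolidine (0.3 equiv), catecholborane, PhMe, −78 → −40 °C; MeOH, evaporate
Reagents that add atoms: none
Why: Corey–Bakshi–Shibata reduction, in which the (S)-oxazaborolidine treats the quaternary C1 as the large and the C3 methylene as the small ketone substituent, should deliver hydride to give the (2R)-alcohol under reagent control while the silyl enol ether, the lactone and the alkenes stay untouched.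

Step 14
Reactants: 22 (2R)-alcohol of 21
Product: 24 cyclohexenone triol (C12 ketone with C13=C14; free 2-OH, 8-OH, 9-OH; 5,6-seco with C5 isopropenyl and C6 vinyl), via acetoxysilyl ether 23 (not isolated)
Conditions: Pd(OAc)2 (1.2 equiv), MeCN, rt; then HF·pyridine, THF, 0 °C
Reagents that add atoms: none
Why: Saegusa–Ito oxidation, in which Pd(OAc)2 turns the bridgehead silyl enol ether into the C13 palladium enolate and syn β-hydride elimination from C14 gives the C13=C14 enone regiospecifically, is followed by fluoride cleavage of the remaining Si–O9 bond under conditions too mild to epimerise C11.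

Step 15
Reactants: 24 cyclohexenone triol
Product: 25 2,9-di-O-acetate of 24
Conditions: Ac2O, pyridine, DMAP (cat.), CH2Cl2, 0 °C → rt
Reagents that add atoms: acetic anhydride, CC(=O)OC(C)=O
Why: DMAP-catalysed acylation should esterify the two secondary hydroxyls (O2 and O9) while the hindered tertiary 8-OH does not react.

Step 16
Reactants: 25 enone diacetate
Product: 26 (12S)-allylic alcohol (12-OH cis to the C11 methyl)
Conditions: NaBH4, CeCl3·7H2O, MeOH, −78 °C
Reagents that add atoms: none
Why: Luche 1,2-reduction, in which the preferred half-chair (both ring methyls pseudo-equatorial, the C9 chain axial) should expose the face of C12 opposite the axial C9 substituent to hydride, should give the alcohol with OH cis to the C11 methyl.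

Step 17
Reactants: 26 (12S)-allylic alcohol
Product: 27 (12R)-butanoate, the 5,6-seco diene of 28
Conditions: PPh3, DIAD, butanoic acid, PhMe, 0 °C → rt
Reagents that add atoms: butanoic acid, CCCC(=O)O
Why: Mitsunobu esterification should proceed with SN2 inversion at C12 to give the butanoate trans to the C11 methyl as in the target, the SN2' path being blocked because C14 is neopentyl and the tertiary 8-OH being inert.

Step 18
Reactants: 27 5,6-seco diene
Product: 28 CNP0211702.1
Conditions: second-generation Hoveyda–Grubbs catalyst (10 mol %), PhMe (0.5 mM), 80 °C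
Reagents that add atoms: none
Why: Ring-closing metathesis, in which the catalyst loads on the monosubstituted vinyl group and closes onto the 1,1-disubstituted alkene with loss of ethene, should give the ten-membered ring with the (Z)-trisubstituted C5=C6 alkene (cis being the more stable geometry of a cyclodecene), the hindered cyclohexene and the esters being spectators.

**Compound list**

1 | 1,2:5,6-di-O-isopropylidene-α-D-glucofuranose | CC1(C)OC[C@@H](O1)[C@H]2O[C@@H]3OC(C)(C)O[C@@H]3[C@H]2O | starting material
2 | 1,2:5,6-di-O-isopropylidene-α-D-ribo-hexofuranos-3-ulose | CC1(C)OC[C@@H](O1)[C@H]2O[C@@H]3OC(C)(C)O[C@@H]3C2=O | intermediate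
3 | N,N-dimethylpropanamide | CCC(=O)N(C)C | starting material
4 | 3-C-[(2R)-1-(dimethylamino)-1-oxopropan-2-yl]-1,2:5,6-di-O-isopropylidene-α-D-allofuranose | CC1(C)OC[C@@H](O1)[C@H]2O[C@@H]3OC(C)(C)O[C@@H]3[C@@]2(O)[C@@H](C)C(=O)N(C)C | intermediate
5 | 3-C-[(2R)-1-(dimethylamino)-1-oxopropan-2-yl]-2,3:5,6-di-O-isopropylidene-D-allofuranose (anomers) | CC1(C)OC[C@@H](O1)[C@H]2OC(O)[C@@H]3OC(C)(C)O[C@]23[C@@H](C)C(=O)N(C)C | intermediate
6 | 1,2-dideoxy-4-C-[(2R)-1-(dimethylamino)-1-oxopropan-2-yl]-3,4:6,7-di-O-isopropylidene-D-allo-hept-1-enitol | C=C[C@@H]1OC(C)(C)O[C@]1([C@@H](C)C(=O)N(C)C)[C@H](O)[C@H]1COC(C)(C)O1 | intermediate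
7 | 5-O-(4-methoxybenzyl) ether of 6 | C=C[C@@H]1OC(C)(C)O[C@]1([C@@H](C)C(=O)N(C)C)[C@H](OCc2ccc(OC)cc2)[C@H]1COC(C)(C)O1 | intermediate
8 | 1,2-dideoxy-4-C-[(2R)-1-(dimethylamino)-1-oxopropan-2-yl]-5-O-(4-methoxybenzyl)-D-allo-hept-1-enitol (tetraol amide) | C=C[C@H](O)[C@@](O)([C@@H](C)C(=O)N(C)C)[C@H](OCc1ccc(OC)cc1)[C@H](O)CO | intermediate
9 | (3R,4S,5S)-4-[(1R,2R)-2,3-dihydroxy-1-(4-methoxybenzyloxy)propyl]-5-ethenyl-4-hydroxy-3-methyloxolan-2-one (ethenyl, OH and methyl mutually cis) | C=C[C@@H]1OC(=O)[C@H](C)[C@@]1(O)[C@H](OCc2ccc(OC)cc2)[C@H](O)CO | intermediate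
10 | (2S)-2-[(2S,3S,4R)-2-ethenyl-3-hydroxy-4-methyl-5-oxooxolan-3-yl]-2-(4-methoxybenzyloxy)acetaldehyde | C=C[C@@H]1OC(=O)[C@H](C)[C@@]1(O)[C@H](OCc2ccc(OC)cc2)C=O | intermediate
11 | 4-methylpent-4-enoic acid | CC(=C)CCC(=O)O | starting material
12 | ethyltriphenylphosphonium bromide | CC[P+](c1ccccc1)(c1ccccc1)c1ccccc1.[Br-] | starting material
13 | 4-methylpent-4-enoyl chloride | CC(=C)CCC(Cl)=O | intermediate
14 | ethylidene(triphenyl)phosphorane | CC=P(c1ccccc1)(c1ccccc1)c1ccccc1 | intermediate
15 | 6-methyl-2-(triphenyl-λ5-phosphanylidene)hept-6-en-3-one | CC(=C)CCC(=O)C(C)=P(c1ccccc1)(c1ccccc1)c1ccccc1 | intermediate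
16 | 5-ethenyl-4-hydroxy-4-[(1R,2E)-1-(4-methoxybenzyloxy)-3,7-dimethyl-4-oxoocta-2,7-dien-1-yl]-3-methyloxolan-2-one, ring configured as in 9 | C=C[C@@H]1OC(=O)[C@H](C)[C@@]1(O)[C@H](OCc2ccc(OC)cc2)/C=C(\C)C(=O)CCC(C)=C | intermediate
17 | 5-ethenyl-4-hydroxy-4-[(1R,2E)-1-hydroxy-3,7-dimethyl-4-oxoocta-2,7-dien-1-yl]-3-methyloxolan-2-one, ring configured as in 9 | C=C[C@@H]1OC(=O)[C@H](C)[C@@]1(O)[C@H](O)/C=C(\C)C(=O)CCC(C)=C | intermediate
18 | pent-1-en-3-one | CCC(=O)C=C | starting material
19 | [(3Z)-penta-1,3-dien-3-yloxy]di(propan-2-yl)silyl trifluoromethanesulfonate | C/C=C(\O[Si](C(C)C)(C(C)C)OS(=O)(=O)C(F)(F)F)C=C | intermediate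
20 | 17 with its C9 oxygen bound to Si(iPr)2–O–[(3Z)-penta-1,3-dien-3-yl] (silyl-ketal-tethered triene) | C=C[C@@H]1OC(=O)[C@H](C)[C@@]1(O)[C@H](O[Si](C(C)C)(C(C)C)O/C(C=C)=C\C)/C=C(\C)C(=O)CCC(C)=C | intermediate
21 | 3,3-di(propan-2-yl)-2,4-dioxa-3-silabicyclo[4.3.1]dec-1(9)-ene cycloadduct: lactone on C9, CH3 and 4-methylpent-4-enoyl on C1, CH3 on C11; C1, C9, C10, C11 as in 28 | C=C[C@@H]1OC(=O)[C@H](C)[C@@]1(O)[C@@H]2O[Si](C(C)C)(C(C)C)OC3=CC[C@](C)(C(=O)CCC(C)=C)[C@@H]2[C@H]3C | intermediate
22 | (2R)-alcohol of 21 (C2 carbinol as in 28) | C=C[C@@H]1OC(=O)[C@H](C)[C@@]1(O)[C@@H]2O[Si](C(C)C)(C(C)C)OC3=CC[C@](C)([C@H](O)CCC(C)=C)[C@@H]2[C@H]3C | intermediate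
23 | cyclohex-13-en-12-one with 9-O-[acetoxydi(propan-2-yl)silyl], free 2-OH and 8-OH | C=C[C@@H]1OC(=O)[C@H](C)[C@@]1(O)[C@H](O[Si](C(C)C)(C(C)C)OC(C)=O)[C@H]2[C@@H](C)C(=O)C=C[C@]2(C)[C@H](O)CCC(C)=C | intermediate
24 | 5,6-seco cyclohex-13-en-12-one with free 2-OH, 8-OH, 9-OH; stereocentres as in 28 | C=C[C@@H]1OC(=O)[C@H](C)[C@@]1(O)[C@H](O)[C@H]2[C@@H](C)C(=O)C=C[C@]2(C)[C@H](O)CCC(C)=C | intermediate
25 | 2,9-di-O-acetate of 24 | C=C[C@@H]1OC(=O)[C@H](C)[C@@]1(O)[C@H](OC(C)=O)[C@H]2[C@@H](C)C(=O)C=C[C@]2(C)[C@H](OC(C)=O)CCC(C)=C | intermediate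
26 | (12S)-allylic alcohol from 25 (12-OH cis to the C11 methyl; C12 epimeric to 28) | C=C[C@@H]1OC(=O)[C@H](C)[C@@]1(O)[C@H](OC(C)=O)[C@H]2[C@@H](C)[C@@H](O)C=C[C@]2(C)[C@H](OC(C)=O)CCC(C)=C | intermediate
27 | 5,6-seco diene of 28: (12R)-butanoate, 2,9-diacetate, 8-OH, C5 isopropenyl, C6 vinyl | C=C[C@@H]1OC(=O)[C@H](C)[C@@]1(O)[C@H](OC(C)=O)[C@H]2[C@@H](C)[C@H](OC(=O)CCC)C=C[C@]2(C)[C@H](OC(C)=O)CCC(C)=C | intermediate
28 | CNP0211702.1 | CCCC(=O)O[C@@H]1C=C[C@@]2(C)[C@H]([C@H]1C)[C@@H](OC(C)=O)[C@@]1(O)[C@H](/C=C(/C)CC[C@H]2OC(C)=O)OC(=O)[C@@H]1C | target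

**Step count**

Total steps: 18. Longest linear sequence: 17 steps (from 1 through steps 1–7 and 9–18; step 8 is the side branch).

**Steps most likely to fail, with fallbacks**

Step 12 (key cycloaddition). The bridgehead-alkene strain of the seven-membered silacycle may raise the barrier so far that loss of the dienol ether (hydrolysis, hydrogen shift) or intermolecular reaction takes over. The fallback lengthens the tether by one Si–O unit and sets out from 17 (with 18). Ketone 18 is enol-silylated with 1,3-dichloro-1,1,3,3-tetraisopropyldisiloxane (Et3N, NaI, MeCN), and the chlorodisiloxane is coupled with 17 (imidazole, DMF) to give the disiloxane-tethered triene F1. Heating should then give the cycloadduct with a nine-membered O–Si–O–Si–O bridge F2, a bicyclo[6.3.1] bridgehead alkene with little strain, formed with the same tether-enforced regiochemistry and the same A(1,3) facial control. CBS reduction as in step 13 gives the (2R)-alcohol F3, and Pd(OAc)2 followed by HF·pyridine as in step 14 comes back to the route at 24.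

Step 18 (ring-closing metathesis). Cross-metathesis oligomerisation, or erosion of alkene geometry, may win because a trisubstituted alkene must form in a ten-membered ring from two chains that sit trans on the cyclohexene and carry bulky esters. The fallback closes the ring earlier and sets out from 24. In 24 a hydrogen bond between the 2-OH and 9-OH can hold the two chains gauche and the ester bulk is absent. Ring-closing metathesis under the step 18 conditions should give the macrocyclic enone diol F4. Acetylation as in step 15 gives the macrocyclic enone diacetate F5, Luche reduction gives the macrocyclic (12S)-allylic alcohol F6, and Mitsunobu esterification with butanoic acid as in step 17 comes back to the route at 28.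

Step 16 (Luche reduction). Facial discrimination may be poor if both half-chairs of the cyclohexenone are populated, giving a mixture of C12 epimers. The fallback makes the sequence stereoconvergent and sets out from 25. The epimeric alcohols are separated; 26 continues through step 17 with inversion, while the (12R)-allylic alcohol F7 is acylated with retention (butanoic anhydride, DMAP, pyridine). Both streams come back to the route at 27.

Further compounds
F1 | step 12 | disiloxane-tethered triene: 17 with its C9 oxygen bound to Si(iPr)2–O–Si(iPr)2–O–[(3Z)-penta-1,3-dien-3-yl] | C=C[C@@H]1OC(=O)[C@H](C)[C@@]1(O)[C@H](O[Si](C(C)C)(C(C)C)O[Si](C(C)C)(C(C)C)O/C(C=C)=C\C)/C=C(\C)C(=O)CCC(C)=C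
F2 | step 12 | cycloadduct with nine-membered O–Si–O–Si–O bridge between C9 and C12 (C2 ketone), stereocentres as in 21 | C=C[C@@H]1OC(=O)[C@H](C)[C@@]1(O)[C@@H]2O[Si](C(C)C)(C(C)C)O[Si](C(C)C)(C(C)C)OC3=CC[C@](C)(C(=O)CCC(C)=C)[C@@H]2[C@H]3C
F3 | step 12 | (2R)-alcohol of F2 | C=C[C@@H]1OC(=O)[C@H](C)[C@@]1(O)[C@@H]2O[Si](C(C)C)(C(C)C)O[Si](C(C)C)(C(C)C)OC3=CC[C@](C)([C@H](O)CCC(C)=C)[C@@H]2[C@H]3C
F4 | step 18 | macrocyclic enone diol (28 with C12 ketone and free 2-OH and 9-OH) | O=C1C=C[C@@]2(C)[C@H]([C@H]1C)[C@@H](O)[C@@]1(O)[C@H](/C=C(/C)CC[C@H]2O)OC(=O)[C@@H]1C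
F5 | step 18 | macrocyclic enone 2,9-diacetate | O=C1C=C[C@@]2(C)[C@H]([C@H]1C)[C@@H](OC(C)=O)[C@@]1(O)[C@H](/C=C(/C)CC[C@H]2OC(C)=O)OC(=O)[C@@H]1C
F6 | step 18 | macrocyclic (12S)-allylic alcohol (12-epi-12-O-debutanoyl 28) | O[C@H]1C=C[C@@]2(C)[C@H]([C@H]1C)[C@@H](OC(C)=O)[C@@]1(O)[C@H](/C=C(/C)CC[C@H]2OC(C)=O)OC(=O)[C@@H]1C
F7 | step 16 | (12R)-allylic alcohol, C12 epimer of 26 | C=C[C@@H]1OC(=O)[C@H](C)[C@@]1(O)[C@H](OC(C)=O)[C@H]2[C@@H](C)[C@H](O)C=C[C@]2(C)[C@H](OC(C)=O)CCC(C)=C
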